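**Plan**
- Retrosynthesis: C8–C9 and C10–C21 are cut together (rings B and C), then C21–C22 (acetylide + aldehyde). The ring D seco keto-aldehyde comes from an octalone template opened at C10=C21; the ring A side chain comes from a Rh 1,4-addition.
- Enabling feature: the C9 carbinol lies between quaternary C10 (ring C) and C8 of the homoallylic unit C9–C8–C3=C2 (rings A/B). An aldehyde enol ether C9=C10 can therefore first be alkylated at C10 and then close onto the cyclopentene through C9. The saturated C22–C23 of ring B can carry a temporary alkyne whose Co2(CO)6 complex stabilises a cation at C21.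
- Forward order: ring D fragment (steps 1–6), ring A fragment (7–11), union (12), chain adjustment to the (Z)-enol ether and cobalt complex (13–17), rings C and B in one operation (18), removal of cobalt, the extra unsaturation and the silyl groups (19–21).
- Stereochemistry: C14 from a d'Angelo Michael reaction; C20 from Li/NH3 reduction of the template enone; C5 from commercial (R)-4-silyloxycyclopentenone and C6 from anti cuprate addition; C21, C10, C9 and C8 in step 18; C2 is a temporary centre set by Rh/BINAP.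

Key step: step 18

Remark: C1–C23 are position labels only (C1 = methyl on C2; C2=C3 alkene; ring A = C3, C4, C5(O), C6 (methyl C7), C8; C9 carbinol; C10 (methyl C11); C12, C13; C14 (methyl C15); C16, C17, C18(Me2), C19, C20; C21; C22, C23); the two commercial ketones and (R)-4-(TBSO)cyclopent-2-enone are taken as purchasable.

**Step 1**
Reactants: 1 3,3-dimethylcyclohexanone
Product: 2 2,5,5-trimethylcyclohexanone (racemic)
Conditions: LDA, THF, −78 °C; MeI, −78 → 0 °C
Reagents that add atoms: iodomethane, CI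
Why: Kinetic deprotonation occurs at the CH2 remote from the neopentyl position, and alkylation of that enolate gives the 2-methyl ketone (ketone α-alkylation).

**Step 2**
Reactants: 2 2,5,5-trimethylcyclohexanone; 3 methyl vinyl ketone
Product: 6 (S)-2,5,5-trimethyl-2-(3-oxobutyl)cyclohexan-1-one, via imine 4 (not isolated), via Michael-adduct imine 5 (not isolated)
Conditions: (R)-1-phenylethylamine, TsOH (cat.), toluene, reflux; then 3, THF, 25 °C; then aq. AcOH
Reagents that add atoms: water, O
Why: d'Angelo deracemising Michael reaction: the secondary enamine tautomer of the chiral imine adds through its more substituted carbon on the face away from the phenyl group, which should set quaternary C14 as S, and hydrolysis returns the ketone.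

**Step 3**
Reactants: 6 (S)-2,5,5-trimethyl-2-(3-oxobutyl)cyclohexan-1-one
Product: 7 (S)-4a,7,7-trimethyl-4,4a,5,6,7,8-hexahydronaphthalen-2(3H)-one
Conditions: KOH (cat.), EtOH, reflux
Reagents that add atoms: none
Why: Intramolecular aldol condensation (second half of a Robinson annulation) closes a temporary cyclohexenone that relays C14 to C20.

**Step 4**
Reactants: 7 (S)-4a,7,7-trimethyl-4,4a,5,6,7,8-hexahydronaphthalen-2(3H)-one
Product: 9 (4aS,8aS)-4a,7,7-trimethyl-3,4,4a,5,6,7,8,8a-octahydronaphthalen-2-yl trifluoromethanesulfonate (trans-fused), via lithium enolate 8 (not isolated)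
Conditions: Li, NH3(l)/THF, t-BuOH (1 equiv), −78 °C; evaporate NH3; PhNTf2, THF, −78 → 0 °C
Reagents that add atoms: N-phenylbis(trifluoromethanesulfonimide), O=S(=O)(N(c1ccccc1)S(=O)(=O)C(F)(F)F)C(F)(F)F
Why: Dissolving-metal reduction of the enone protonates C20 axially to give the trans ring fusion (H20 anti to the C14 methyl), and the regiodefined enolate is trapped on oxygen as the enol triflate.

**Step 5**
Reactants: 9 trans-fused enol triflate
Product: 10 (4aS,8aS)-2,4a,7,7-tetramethyl-3,4,4a,5,6,7,8,8a-octahydronaphthalene (trans-fused)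
Conditions: MeMgBr, Fe(acac)3 (5 mol %), THF/NMP, −20 → 0 °C
Reagents that add atoms: methylmagnesium bromide, C[Mg]Br
Why: Iron-catalysed Kumada-type cross-coupling of the alkenyl triflate installs the methyl group that becomes C11.

**Step 6**
Reactants: 10 trans-fused methyl octalin
Product: 12 (1R,2S)-2,5,5-trimethyl-2-(3-oxobutyl)cyclohexane-1-carbaldehyde, via ozonide 11 (not isolated)
Conditions: O3, CH2Cl2, −78 °C; Me2S, −78 → 20 °C; used at once
Reagents that add atoms: ozone, [O-][O+]=O
Why: Ozonolysis cleaves the C10=C21 alkene of the template ring to unveil the C21 aldehyde and the C10 methyl ketone without touching C14 or C20.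

**Step 7**
Reactants: 13 (R)-4-[(tert-butyldimethylsilyl)oxy]cyclopent-2-en-1-one
Product: 15 (3R,4R)-4-[(tert-butyldimethylsilyl)oxy]-3-methylcyclopent-1-en-1-yl trifluoromethanesulfonate, via lithium enolate 14 (not isolated)
Conditions: Me2CuLi (MeLi, CuI), Et2O, −78 °C; PhNTf2, THF, −78 → 0 °C
Reagents that add atoms: lithium dimethylcuprate, [Li+].C[Cu-]C; N-phenylbis(trifluoromethanesulfonimide), O=S(=O)(N(c1ccccc1)S(=O)(=O)C(F)(F)F)C(F)(F)F
Why: Gilman conjugate addition anti to the silyloxy group sets C6 trans to C5–O, and O-triflation of the regiospecific enolate fixes the C3=C8 alkene.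

**Step 8**
Reactants: 15 ring A enol triflate
Product: 16 2-[(3R,4R)-4-[(tert-butyldimethylsilyl)oxy]-3-methylcyclopent-1-en-1-yl]-4,4,5,5-tetramethyl-1,3,2-dioxaborolane
Conditions: B2pin2, PdCl2(PPh3)2 (3 mol %), PPh3, PhOK, toluene, 50 °C
Reagents that add atoms: bis(pinacolato)diboron, CC1(C)OB(OC1(C)C)B1OC(C)(C)C(C)(C)O1
Why: Miyaura borylation of an alkenyl triflate.

**Step 9**
Reactants: 16 ring A alkenylboronate; 17 ethyl (E)-but-2-enoate
Product: 18 ethyl (3R)-3-[(3R,4R)-4-[(tert-butyldimethylsilyl)oxy]-3-methylcyclopent-1-en-1-yl]butanoate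
Conditions: [Rh(cod)Cl]2 (2.5 mol %), (S)-BINAP (6 mol %), aq. KOH, dioxane, 60 °C
Reagents that add atoms: none
Why: Hayashi–Miyaura Rh-catalysed 1,4-addition of the alkenylboronate; the ligand enantiomer is chosen to give the (3R) adduct so that later intermediates are single epimers at the temporary C2 centre.

**Step 10**
Reactants: 18 ring A ester
Product: 19 (3R)-3-[(3R,4R)-4-[(tert-butyldimethylsilyl)oxy]-3-methylcyclopent-1-en-1-yl]butanal
Conditions: DIBAL-H, CH2Cl2, −78 °C; Rochelle salt
Reagents that add atoms: none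
Why: Partial ester reduction stops at the aldehyde because the tetrahedral aluminate survives at −78 °C.

**Step 11**
Reactants: 19 ring A aldehyde
Product: 21 (3R)-3-[(3R,4R)-4-[(tert-butyldimethylsilyl)oxy]-3-methylcyclopent-1-en-1-yl]but-1-yne, via alkenyl nonaflate 20 (not isolated)
Conditions: C4F9SO2F, P2-Et phosphazene base (2.2 equiv), DMF, 0 → 20 °C
Reagents that add atoms: none
Why: Enolate O-sulfonylation and base-induced elimination of the alkenyl nonaflate convert RCH2CHO into RC≡CH without change in carbon count; C2 is not enolisable in this step.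

**Step 12**
Reactants: 21 ring A alkyne; 12 ring D keto-aldehyde
Product: 23 propargylic alcohol (C21-OH as both epimers; C10 methyl ketone; C22≡C23), via lithium acetylide 22 (not isolated)
Conditions: n-BuLi, THF, −78 °C; then 12, −78 °C; aq. NH4Cl
Reagents that add atoms: none
Why: 1,2-Addition of the lithium acetylide to the aldehyde, which is far more electrophilic than the methyl ketone at −78 °C; C21 is left uncontrolled because it is ionised in step 18.

**Step 13**
Reactants: 23 propargylic alcohol
Product: 24 C21 methyl ether of 23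
Conditions: Me3OBF4, 1,8-bis(dimethylamino)naphthalene, CH2Cl2, 0 → 20 °C
Reagents that add atoms: trimethyloxonium tetrafluoroborate, C[O+](C)C.F[B-](F)(F)F
Why: O-Methylation under non-basic conditions gives an ether that survives the ylide and oxidation steps and later serves as the leaving group.

**Step 14**
Reactants: 24 C21 methyl ether
Product: 26 C9 aldehyde (C10 epimers), via methyl enol ether 25 (not isolated)
Conditions: Ph3P(CH2OMe)Cl, KHMDS, THF, 0 → 20 °C; then 1 M HCl, THF, 20 °C
Reagents that add atoms: (methoxymethylene)triphenylphosphorane, COC=P(c1ccccc1)(c1ccccc1)c1ccccc1; water, O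
Why: Wittig methoxymethylenation of the methyl ketone and hydrolysis of the enol ether add C9 as an aldehyde; the C10 configuration is irrelevant because C10 becomes sp2 in the next step.

**Step 15**
Reactants: 26 C9 aldehyde
Product: 27 (E)-enal (C10=C12)
Conditions: IBX·4-methoxypyridine N-oxide, DMSO, 20 °C
Reagents that add atoms: none
Why: IBX dehydrogenation of the aldehyde through its enol should give the more substituted, conjugated (E)-enal.

**Step 16**
Reactants: 27 (E)-enal
Product: 28 (Z)-triethylsilyl enol ether (C9=C10, O cis to C12)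
Conditions: Et3SiH, RhCl(PPh3)3 (1 mol %), THF, 50 °C
Reagents that add atoms: triethylsilane, CC[SiH](CC)CC
Why: Rh-catalysed 1,4-hydrosilylation through the s-cis enal places oxygen cis to the former β-carbon, which defines the (Z)-enol ether needed for C10 control.

**Step 17**
Reactants: 28 (Z)-silyl enol ether
Product: 29 hexacarbonyldicobalt complex of 28 (C22≡C23)
Conditions: Co2(CO)8, CH2Cl2, 20 °C
Reagents that add atoms: dicobalt octacarbonyl, O=C=[Co](=C=O)(=C=O)(=C=O)[Co](=C=O)(=C=O)(=C=O)=C=O
Why: Alkyne complexation (Nicholas complex) bends the alkyne and provides the group that will stabilise a cation at C21.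

**Step 18**
Reactants: 29 cobalt-complexed (Z)-silyl enol ether
Product: 31 tetracyclic hexacarbonyldicobalt complex (5-OTBS; 9-OTES; C2=C3 alkene), via silyloxocarbenium triflate 30 (not isolated)
Conditions: TMSOTf (1.3 equiv), 2,6-di-tert-butyl-4-methylpyridine (1.5 equiv), CH2Cl2 (0.005 M), −78 → −20 °C; aq. NaHCO3
Reagents that add atoms: none
Why: Proposed new method: TMSOTf removes the C21 methoxy group to give the Co2(CO)6-stabilised propargylic (Nicholas) cation, into which both C21 epimers converge; the (Z)-silyl enol ether attacks it through C10 (ring C, 6-(enolexo)-exo-trig) and the silyloxocarbenium ion so formed at C9 is captured by the C8=C3 cyclopentene (ring B, 8-endo-trig Prins closure, eased by the bend of the complexed alkyne), after which the C3 cation relays by 1,2-hydride shift to the cobalt-stabilised C2 cation and loses H3 to the hindered base to leave the tetrasubstituted C2=C3 alkene. The closest known reaction types are the Lewis-acid Nicholas cyclisation of silyl enol ethers onto cobalt-complexed propargylic cations (which gives complexed cycloalkynes) and Mukaiyama-aldol–Prins cascades, in which the oxocarbenium ion left by an enol ether after C–C bond formation is trapped by an alkene. C21 should be set by a chair transition state with the bulky cluster equatorial and anti to H20, and C10 by A(1,3) strain in the (Z)-enol ether, which forces C9 equatorial and the methyl group axial. C9 should follow from an open antiperiplanar Prins transition state with the OSiEt3 group turned away from ring A, and C8 from attack anti to the C5 silyloxy group. The step needs the cation to choose the enol ether over the cyclopentene, which the far higher nucleophilicity of the enol ether and the strain of a six-membered ring containing the complexed alkyne (C8 to C21) should secure, and it needs one alkene regioisomer, which the cobalt-stabilised C2 cation should secure as a thermodynamic funnel.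

**Step 19**
Reactants: 31 tetracyclic cobalt complex
Product: 32 (22Z)-diene bis-silyl ether (C22=C23 and C2=C3)
Conditions: Bu3SnH, benzene, 65 °C
Reagents that add atoms: none
Why: Reductive decomplexation of a cyclic alkyne–cobalt complex with tin hydride gives the cis-alkene directly and avoids the strained free cyclooctenyne.

**Step 20**
Reactants: 32 (22Z)-diene
Product: 33 5-O-TBS-9-O-TES ether of the target
Conditions: TsNHNH2, NaOAc, DME/H2O, 85 °C
Reagents that add atoms: none
Why: Diimide reduction is a concerted syn hydrogen transfer that is fast for the cis-disubstituted C22=C23 alkene and should leave the tetrasubstituted C2=C3 alkene untouched.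

**Step 21**
Reactants: 33 bis-silyl ether
Product: 34 CNP0213887.1 (target diol)
Conditions: TBAF, THF, 50 °C
Reagents that add atoms: none
Why: Fluoride-mediated cleavage of both silyl ethers.

**Compound list**
1 | 3,3-dimethylcyclohexanone | CC1(C)CCCC(=O)C1 | starting material
2 | 2,5,5-trimethylcyclohexanone (racemic) | CC1CCC(C)(C)CC1=O | intermediate
3 | methyl vinyl ketone | CC(=O)C=C | starting material
4 | (R)-N-(1-phenylethyl)imine of 2 | C[C@@H](N=C1CC(C)(C)CCC1C)c1ccccc1 | intermediate
5 | Michael-adduct imine (C14 quaternary) | CC(=O)CC[C@]1(C)CCC(C)(C)CC1=N[C@H](C)c1ccccc1 | intermediate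
6 | (S)-2,5,5-trimethyl-2-(3-oxobutyl)cyclohexan-1-one | CC(=O)CC[C@]1(C)CCC(C)(C)CC1=O | intermediate
7 | (S)-4a,7,7-trimethyl-4,4a,5,6,7,8-hexahydronaphthalen-2(3H)-one | O=C1CC[C@]2(C)CCC(C)(C)CC2=C1 | intermediate
8 | lithium enolate of the trans-decalone | [Li]OC1=C[C@@H]2CC(C)(C)CC[C@@]2(C)CC1 | intermediate
9 | (4aS,8aS)-4a,7,7-trimethyl-3,4,4a,5,6,7,8,8a-octahydronaphthalen-2-yl trifluoromethanesulfonate (trans-fused) | O=S(=O)(OC1=C[C@@H]2CC(C)(C)CC[C@@]2(C)CC1)C(F)(F)F | intermediate
10 | (4aS,8aS)-2,4a,7,7-tetramethyl-3,4,4a,5,6,7,8,8a-octahydronaphthalene (trans-fused) | CC1=C[C@@H]2CC(C)(C)CC[C@@]2(C)CC1 | intermediate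
11 | ozonide (1,2,4-trioxolane) of 10 | CC12CC[C@]3(C)CCC(C)(C)C[C@H]3C(O1)OO2 | intermediate
12 | (1R,2S)-2,5,5-trimethyl-2-(3-oxobutyl)cyclohexane-1-carbaldehyde (CHO trans to the oxobutyl chain) | O=C[C@@H]1CC(C)(C)CC[C@@]1(C)CCC(C)=O | intermediate
13 | (R)-4-[(tert-butyldimethylsilyl)oxy]cyclopent-2-en-1-one | O=C1C=C[C@H](O[Si](C)(C)C(C)(C)C)C1 | starting material
14 | lithium enolate after cuprate addition (3-Me trans to 4-OTBS) | [Li]OC1=C[C@@H](C)[C@H](O[Si](C)(C)C(C)(C)C)C1 | intermediate
15 | (3R,4R)-4-[(tert-butyldimethylsilyl)oxy]-3-methylcyclopent-1-en-1-yl trifluoromethanesulfonate | O=S(=O)(OC1=C[C@@H](C)[C@H](O[Si](C)(C)C(C)(C)C)C1)C(F)(F)F | intermediate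
16 | 2-[(3R,4R)-4-[(tert-butyldimethylsilyl)oxy]-3-methylcyclopent-1-en-1-yl]-4,4,5,5-tetramethyl-1,3,2-dioxaborolane | CC1(C)OB(OC1(C)C)C1=C[C@@H](C)[C@H](O[Si](C)(C)C(C)(C)C)C1 | intermediate
17 | ethyl (E)-but-2-enoate | CCOC(=O)/C=C/C | starting material
18 | ethyl (3R)-3-[(3R,4R)-4-[(tert-butyldimethylsilyl)oxy]-3-methylcyclopent-1-en-1-yl]butanoate | CCOC(=O)C[C@@H](C)C1=C[C@@H](C)[C@H](O[Si](C)(C)C(C)(C)C)C1 | intermediate
19 | (3R)-3-[(3R,4R)-4-[(tert-butyldimethylsilyl)oxy]-3-methylcyclopent-1-en-1-yl]butanal | O=CC[C@@H](C)C1=C[C@@H](C)[C@H](O[Si](C)(C)C(C)(C)C)C1 | intermediate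
20 | alkenyl nonaflate of 19 (E/Z) | O=S(=O)(OC=C[C@@H](C)C1=C[C@@H](C)[C@H](O[Si](C)(C)C(C)(C)C)C1)C(F)(F)C(F)(F)C(F)(F)C(F)(F)F | intermediate
21 | (3R)-3-[(3R,4R)-4-[(tert-butyldimethylsilyl)oxy]-3-methylcyclopent-1-en-1-yl]but-1-yne | C#C[C@@H](C)C1=C[C@@H](C)[C@H](O[Si](C)(C)C(C)(C)C)C1 | intermediate
22 | lithium acetylide of 21 | [Li]C#C[C@@H](C)C1=C[C@@H](C)[C@H](O[Si](C)(C)C(C)(C)C)C1 | intermediate
23 | propargylic alcohol (C21-OH both epimers; C10 methyl ketone; C22≡C23 joins the ring D and ring A fragments) | CC(=O)CC[C@]1(C)CCC(C)(C)C[C@H]1C(O)C#C[C@@H](C)C1=C[C@@H](C)[C@H](O[Si](C)(C)C(C)(C)C)C1 | intermediate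
24 | C21 methyl ether of 23 | CC(=O)CC[C@]1(C)CCC(C)(C)C[C@H]1C(OC)C#C[C@@H](C)C1=C[C@@H](C)[C@H](O[Si](C)(C)C(C)(C)C)C1 | intermediate
25 | methyl enol ether at C9=C10 (E/Z) | COC=C(C)CC[C@]1(C)CCC(C)(C)C[C@H]1C(OC)C#C[C@@H](C)C1=C[C@@H](C)[C@H](O[Si](C)(C)C(C)(C)C)C1 | intermediate
26 | C9 aldehyde (C10 epimers) | O=CC(C)CC[C@]1(C)CCC(C)(C)C[C@H]1C(OC)C#C[C@@H](C)C1=C[C@@H](C)[C@H](O[Si](C)(C)C(C)(C)C)C1 | intermediate
27 | (E)-enal (C10=C12) | O=C/C(C)=C/C[C@]1(C)CCC(C)(C)C[C@H]1C(OC)C#C[C@@H](C)C1=C[C@@H](C)[C@H](O[Si](C)(C)C(C)(C)C)C1 | intermediate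
28 | (Z)-triethylsilyl enol ether (C9=C10; O cis to C12) | CC[Si](CC)(CC)O/C=C(/C)CC[C@]1(C)CCC(C)(C)C[C@H]1C(OC)C#C[C@@H](C)C1=C[C@@H](C)[C@H](O[Si](C)(C)C(C)(C)C)C1 | intermediate
29 | hexacarbonyldicobalt complex of 28 (C22, C23 bridged by Co2(CO)6) | CC[Si](CC)(CC)O/C=C(/C)CC[C@]1(C)CCC(C)(C)C[C@H]1C(OC)C23[Co]4(=C=O)(=C=O)(=C=O)[Co]2(=C=O)(=C=O)(=C=O)C34[C@@H](C)C1=C[C@@H](C)[C@H](O[Si](C)(C)C(C)(C)C)C1 | intermediate
30 | C9 silyloxocarbenium triflate (ring C closed; C10 methyl axial; H21 anti to H20) | CC[Si](CC)(CC)[O+]=C[C@@]1(C)CC[C@]2(C)CCC(C)(C)C[C@H]2[C@@H]1C34[Co]5(=C=O)(=C=O)(=C=O)[Co]3(=C=O)(=C=O)(=C=O)C45[C@@H](C)C1=C[C@@H](C)[C@H](O[Si](C)(C)C(C)(C)C)C1.[O-]S(=O)(=O)C(F)(F)F | intermediate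
31 | tetracyclic hexacarbonyldicobalt complex (5-OTBS; 9-OTES; C2=C3; target configuration at C5, C6, C8, C9, C10, C14, C20, C21) | C/C1=C2\C[C@@H](O[Si](C)(C)C(C)(C)C)[C@H](C)[C@@H]2[C@@H](O[Si](CC)(CC)CC)[C@@]2(C)CC[C@]3(C)CCC(C)(C)C[C@H]3[C@@H]2C45[Co]6(=C=O)(=C=O)(=C=O)[Co]4(=C=O)(=C=O)(=C=O)C156 | intermediate
32 | (22Z)-diene bis-silyl ether | C/C1=C2\C[C@@H](O[Si](C)(C)C(C)(C)C)[C@H](C)[C@@H]2[C@@H](O[Si](CC)(CC)CC)[C@@]2(C)CC[C@]3(C)CCC(C)(C)C[C@H]3[C@@H]2/C=C\1 | intermediate
33 | 5-O-TBS-9-O-TES ether of the target | C/C1=C2\C[C@@H](O[Si](C)(C)C(C)(C)C)[C@H](C)[C@@H]2[C@@H](O[Si](CC)(CC)CC)[C@@]2(C)CC[C@]3(C)CCC(C)(C)C[C@H]3[C@@H]2CC1 | intermediate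
34 | CNP0213887.1 | C/C1=C2\C[C@@H](O)[C@H](C)[C@@H]2[C@@H](O)[C@@]2(C)CC[C@]3(C)CCC(C)(C)C[C@H]3[C@@H]2CC1 | target

**Count**
Total steps: 21. Longest linear sequence: 16 (steps 1–6, then 12–21).

**Steps most likely to fail**

1. Step 18 (proposed new method). The cascade may stall after the first bond through desilylation of the oxocarbenium ion. The cyclopentene may be attacked on the wrong face, or proton loss may go toward the wrong carbon. The fallback runs the two halves as separate reactions of known type; it sets out from 29 and comes back at 31. BF3·OEt2 in CH2Cl2 at −78 °C with aqueous work-up should effect only the Nicholas cyclisation onto the silyl enol ether and give the aldehyde cobalt complex F1. Ring B is then closed in its own step by a Me2AlCl-promoted intramolecular carbonyl–ene/Prins cyclisation (CH2Cl2, −78 → 0 °C) to the C9 alcohol complex F2, whose C8/C9 configuration is assigned before going on. A closed ene transition state would favour the C9 epimer, so this is the point to check. TESOTf/2,6-lutidine then gives 31.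

2. Step 15. The oxidant may attack the doubly activated C2–H, or dehydrogenation may run toward the C11 methyl group. The fallback replaces hypervalent-iodine dehydrogenation by selenoxide elimination; it sets out from 26 and comes back at 27. PhSeCl (EtOAc, cat. HCl, 20 °C) should give the α-phenylselanyl aldehyde F3. H2O2/pyridine (CH2Cl2, 0 °C) oxidises it to the selenoxide F4, which undergoes syn-elimination toward C12.

3. Step 12. The acetylide may add to or enolise the methyl ketone. The fallback carries C10 through the union as a carboxylate, which is inert to the acetylide; it sets out from 7 and comes back at 23. Li/NH3 reduction of 7 and trapping with TMSCl/Et3N give the silyl enol ether F5. Ozonolysis (O3; Me2S) gives the aldehyde acid F6. Acetylide 22 (2.2 equiv, THF, −78 °C) gives the hydroxy acid F7. MeLi (3 equiv, THF, 0 °C) converts the lithium carboxylate into the methyl ketone 23.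

**Further compounds**
F1 | step 18 | aldehyde cobalt complex (ring C closed; C9 aldehyde) | O=C[C@@]1(C)CC[C@]2(C)CCC(C)(C)C[C@H]2[C@@H]1C34[Co]5(=C=O)(=C=O)(=C=O)[Co]3(=C=O)(=C=O)(=C=O)C45[C@@H](C)C1=C[C@@H](C)[C@H](O[Si](C)(C)C(C)(C)C)C1
F2 | step 18 | C9 alcohol tetracyclic cobalt complex (5-OTBS) | C/C1=C2\C[C@@H](O[Si](C)(C)C(C)(C)C)[C@H](C)[C@@H]2[C@@H](O)[C@@]2(C)CC[C@]3(C)CCC(C)(C)C[C@H]3[C@@H]2C45[Co]6(=C=O)(=C=O)(=C=O)[Co]4(=C=O)(=C=O)(=C=O)C156
F3 | step 15 | α-phenylselanyl aldehyde (C10) | O=CC(C)([Se]c1ccccc1)CC[C@]1(C)CCC(C)(C)C[C@H]1C(OC)C#C[C@@H](C)C1=C[C@@H](C)[C@H](O[Si](C)(C)C(C)(C)C)C1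
F4 | step 15 | selenoxide of F3 | O=CC(C)([Se](=O)c1ccccc1)CC[C@]1(C)CCC(C)(C)C[C@H]1C(OC)C#C[C@@H](C)C1=C[C@@H](C)[C@H](O[Si](C)(C)C(C)(C)C)C1
F5 | step 12 | trimethylsilyl enol ether of the trans-decalone | C[Si](C)(C)OC1=C[C@@H]2CC(C)(C)CC[C@@]2(C)CC1
F6 | step 12 | 3-[(1S,2R)-2-formyl-1,4,4-trimethylcyclohexyl]propanoic acid | O=C[C@@H]1CC(C)(C)CC[C@@]1(C)CCC(=O)O
F7 | step 12 | hydroxy acid (C21-OH both epimers; C10 carboxylic acid) | O=C(O)CC[C@]1(C)CCC(C)(C)C[C@H]1C(O)C#C[C@@H](C)C1=C[C@@H](C)[C@H](O[Si](C)(C)C(C)(C)C)C1
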